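**Retrosynthetic overview**
1. The target is an endo Diels–Alder-type adduct. Its cyclohexene is numbered C1(Me)=C2H–C3H–C4H–C5H–C6H2, with the flavanone (through its C8) on C3 and a 2,4-dihydroxyphenyl on C5. The plan rests on the C4 acyl group, a 2,4-dihydroxy-3-prenylbenzoyl ring: C1' acyl, C2' OH, C3' prenyl, C4' OH, C5' H, C6' H.
2. That ring is made last. Bonds C1'–C2' and C5'–C6' are cut to give a C4 ethynyl ketone (supplies C1', C6') and 1-methoxy-2-prenyl-1,3-bis(trimethylsilyloxy)butadiene (supplies C2'–C5'); the forward reaction is a [4+2] addition followed by loss of methanol.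
3. The ynone comes from the C4 aldehyde (ethynyl Grignard addition, oxidation). The cyclohexene (bonds C3–C4 and C5–C6; stereocentres C3, C4, C5) comes from an iminium-catalysed endo Diels–Alder reaction of a 2,4-bis(MOM-oxy)cinnamaldehyde with the (2S)-flavanone carrying an (E)-3-methylbuta-1,3-dienyl group on C8.
4. The flavanone comes from a Claisen–Schmidt chalcone of 3-iodoresacetophenone, oxa-Michael ring closure, kinetic resolution by transfer hydrogenation, and a base-free Stille coupling for the diene.
5. Ring order: pyranone ring of the flavanone, then the cyclohexene, then the prenylated resorcinol ring; the five MOM ethers are removed last.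

Key step: step 16

Remark: descriptors 3S,4R,5S use the cyclohexene numbering of the overview; the carbinol carbon of 15 and the ketal carbon of 23 form as mixtures and are destroyed later; MOMCl, Ph3P=CHCHO, Bu3SnH and HC≡CMgBr are taken as commercial reagents.

**Route**

Step 1
Reactants: 1 2,4-dihydroxybenzaldehyde
Product: 2 2,4-bis(methoxymethoxy)benzaldehyde
Conditions: MOMCl (3 equiv), i-Pr2NEt, CH2Cl2, 0 → 40 °C
Reagents that add atoms: chloromethyl methyl ether, COCCl
Why: O-alkylation of both phenols by the reactive α-chloro ether (Williamson type); excess reagent and warming overcome the hydrogen bond of the 2-OH to the aldehyde.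

Step 2
Reactants: 2 2,4-bis(methoxymethoxy)benzaldehyde
Product: 3 (E)-3-[2,4-bis(methoxymethoxy)phenyl]prop-2-enal
Conditions: Ph3P=CHCHO (1.2 equiv), toluene, 80 °C
Reagents that add atoms: (triphenylphosphoranylidene)acetaldehyde, O=CC=P(c1ccccc1)(c1ccccc1)c1ccccc1
Why: Wittig olefination with a stabilised ylide should give the E-enal, and the small excess of ylide limits a second homologation.

Step 3
Reactants: 4 2,4-dihydroxyacetophenone
Product: 5 1-(2,4-dihydroxy-3-iodophenyl)ethanone
Conditions: I2 (0.4 equiv), HIO3 (0.2 equiv), EtOH/H2O, 35 °C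
Reagents that add atoms: iodine, II; iodic acid, OI(=O)=O
Why: Electrophilic aromatic iodination by the I2/HIO3 couple, which is known to iodinate resacetophenone at C3, the position ortho to both hydroxyl groups.

Step 4
Reactants: 5 1-(2,4-dihydroxy-3-iodophenyl)ethanone
Product: 6 1-[2-hydroxy-3-iodo-4-(methoxymethoxy)phenyl]ethanone
Conditions: MOMCl (1.1 equiv), K2CO3, acetone, 0 °C → rt
Reagents that add atoms: chloromethyl methyl ether, COCCl
Why: Selective O-alkylation of the free, more acidic 4-OH, since the 2-OH is held in a hydrogen bond to the ketone and is flanked by iodine.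

Step 5
Reactants: 6 1-[2-hydroxy-3-iodo-4-(methoxymethoxy)phenyl]ethanone; 2 2,4-bis(methoxymethoxy)benzaldehyde
Product: 8 (E)-3-[2,4-bis(methoxymethoxy)phenyl]-1-[2-hydroxy-3-iodo-4-(methoxymethoxy)phenyl]prop-2-en-1-one, via aldol adduct 7 (not isolated)
Conditions: KOH, EtOH/H2O, rt; then AcOH to pH 6
Reagents that add atoms: none
Why: Claisen–Schmidt condensation, in which the methyl ketone enolate adds to the non-enolisable aldehyde and the aldol loses water to the E-enone, while the MOM ethers and the aryl iodide are stable to hydroxide.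

Step 6
Reactants: 8 (E)-2'-hydroxychalcone
Product: 9 racemic 2-[2,4-bis(methoxymethoxy)phenyl]-8-iodo-7-(methoxymethoxy)chroman-4-one
Conditions: NaOAc, EtOH, reflux; unreacted 8 recycled
Reagents that add atoms: none
Why: Intramolecular oxa-Michael addition of the phenoxide to the enone (6-endo-trig) closes the pyranone ring under equilibrium control and creates C2 as a racemate.

Step 7
Reactants: 9 racemic 8-iodoflavanone
Product: 10 (2S)-2-[2,4-bis(methoxymethoxy)phenyl]-8-iodo-7-(methoxymethoxy)chroman-4-one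
Conditions: RhCl(C5Me5)[(R,R)-TsDPEN] (1 mol%), HCO2H/Et3N (5:2), EtOAc, rt, stopped at about 55% conversion; chromatography
Reagents that add atoms: none
Why: Kinetic resolution by asymmetric transfer hydrogenation: the (R,R)-catalyst gives (4R)-carbinols and should do so fast only when that carbonyl face is anti to the 2-aryl group, that is in the (2R)-ketone, so the (2S)-ketone should remain and the (2R,4R)-cis-flavan-4-ol is separated.

Step 8
Reactants: 11 2-methylbut-1-en-3-yne
Product: 12 tributyl[(1E)-3-methylbuta-1,3-dien-1-yl]stannane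
Conditions: Bu3SnH, AIBN (cat.), neat, 80 °C; distillation
Reagents that add atoms: tributyltin hydride, CCCC[SnH](CCCC)CCCC
Why: Radical hydrostannation puts tin on the terminal alkyne carbon, and reversible stannyl radical addition should equilibrate the product towards the E-vinylstannane.

Step 9
Reactants: 10 (2S)-8-iodoflavanone; 12 tributyl[(1E)-3-methylbuta-1,3-dien-1-yl]stannane
Product: 13 (2S)-2-[2,4-bis(methoxymethoxy)phenyl]-7-(methoxymethoxy)-8-[(1E)-3-methylbuta-1,3-dien-1-yl]chroman-4-one
Conditions: Pd(PPh3)4 (5 mol%), CuI (10 mol%), DMF, 60 °C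
Reagents that add atoms: none
Why: Stille coupling with retention of alkene geometry in a base-free medium that should leave the base-labile C2 centre untouched; both oxygens ortho to the new diene are capped, so no chromene can form.

Step 10
Reactants: 13 (2S)-8-dienylflavanone; 3 (E)-3-[2,4-bis(methoxymethoxy)phenyl]prop-2-enal
Product: 14 (3S,4R,5S)-5-[2,4-bis(methoxymethoxy)phenyl]-3-{(2S)-2-[2,4-bis(methoxymethoxy)phenyl]-7-(methoxymethoxy)-4-oxochroman-8-yl}-1-methylcyclohex-1-ene-4-carbaldehyde
Conditions: (5S)-5-benzyl-2,2,3-trimethylimidazolidin-4-one hydrochloride (20 mol%), 3 (3 equiv), MeCN/H2O (95:5), 0 °C → rt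
Reagents that add atoms: none
Why: Iminium-catalysed Diels–Alder reaction: the E-iminium ion of 3 is shielded on the Re face of C-β by the benzyl group and the diene adds endo to the Si face, CH2 terminus to C-β and aryl-bearing terminus to C-α, so the E-geometry of 3 and the catalyst set C4 (R) and C5 (S), the endo transition state sets C3 (S) cis to the formyl group, and the remote flavanone C2 plays no part.

Step 11
Reactants: 14 C4 aldehyde
Product: 15 C4 (1-hydroxyprop-2-yn-1-yl) compound, both carbinol epimers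
Conditions: HC≡CMgBr (1.3 equiv), THF, −78 → −30 °C; aq. NH4Cl
Reagents that add atoms: ethynylmagnesium bromide, C#C[Mg]Br
Why: Grignard 1,2-addition that should be selective for the aldehyde over the chromanone carbonyl, which is deactivated by its ortho and para oxygen donors, while the weakly basic acetylide at low temperature should not enolise C4 or the chromanone.

Step 12
Reactants: 15 propargylic alcohol
Product: 16 C4 ethynyl ketone (3S,4R,5S; flavanone 2S) with five MOM ethers
Conditions: Dess–Martin periodinane, CH2Cl2, 0 °C → rt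
Reagents that add atoms: none
Why: Dess–Martin oxidation of the propargylic alcohol under near-neutral conditions, which should spare the MOM ethers and not epimerise C4 next to the new ketone.

Step 13
Reactants: 17 methyl acetoacetate; 18 prenyl bromide
Product: 19 methyl 2-acetyl-5-methylhex-4-enoate (racemic)
Conditions: K2CO3, acetone, reflux; 17 in excess
Reagents that add atoms: none
Why: SN2 C-alkylation of the stabilised β-keto ester enolate by the allylic bromide, with excess keto ester to limit dialkylation.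

Step 14
Reactants: 19 methyl 2-prenylacetoacetate
Product: 20 methyl 2-(3-methylbut-2-en-1-yl)-3-(trimethylsilyloxy)but-2-enoate
Conditions: Me3SiCl, Et3N, toluene, rt
Reagents that add atoms: chlorotrimethylsilane, C[Si](C)(C)Cl
Why: O-silylation of the β-keto ester enol gives the 3-silyloxy enoate.

Step 15
Reactants: 20 silyl enol ether
Product: 22 1-methoxy-2-(3-methylbut-2-enyl)-1,3-bis(trimethylsilyloxy)buta-1,3-diene, via lithium dienolate 21 (not isolated)
Conditions: LiN(i-Pr)2, THF, −78 °C; then Me3SiCl, −78 → 0 °C; non-aqueous work-up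
Reagents that add atoms: chlorotrimethylsilane, C[Si](C)(C)Cl
Why: Deprotonation of the γ-methyl group gives the extended ester enolate, which is silylated on oxygen to the mixed ketene acetal diene.

Step 16
Reactants: 16 C4 ethynyl ketone; 22 bis(silyloxy)diene (3 equiv)
Product: 25 (3S,4R,5S)-cyclohexenyl 2,4-dihydroxy-3-(3-methylbut-2-enyl)phenyl ketone carrying the five other phenols as MOM ethers, via cycloadduct 23 (not isolated), via bis(trimethylsilyl) ether 24 (not isolated)
Conditions: toluene, 20 → 80 °C, sealed; then 10% aq. citric acid, THF, rt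
Reagents that add atoms: none
Why: Thermal normal-demand [4+2] cycloaddition of the electron-rich diene 22 to the ynone 16, concerted but strongly asynchronous: the CH2 terminus of 22, its most nucleophilic carbon, bonds first to the unsubstituted β-carbon of the ynone and the ketene acetal carbon then bonds to the acyl-bearing α-carbon. The closest known reaction type is the benzannulation of 1-alkoxy-1,3-bis(silyloxy)buta-1,3-dienes with acetylenic esters and ketones, which gives 2,4-dioxygenated aryl carbonyl compounds after loss of the alcohol. The six-membered carbocycle is closed in the intermolecular cycloaddition itself (bonds C1'–C2' and C5'–C6'), giving the cyclohexa-1,4-diene ketal 23; 1,4-elimination of methanol from its ketal carbon and ring CH2 gives the aromatic bis-silyl ether 24, and mild aqueous acid frees both phenols. No lasting stereocentre is formed, since the ketal carbon of 23 is lost on aromatisation, and C3, C4, C5 and the flavanone C2 should be untouched in the neutral, metal-free medium. The step needs regioselectivity, secured by the matched polarisation of the two partners and by the prenyl group on C2 of the diene, which blocks a [3+3] mode through that carbon; it also needs chemoselectivity, and the ynone is the only π-bond of 16 activated enough to react without a Lewis acid.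

Step 17
Reactants: 25 penta-MOM ether of the target
Product: 26 target CNP0157992.1
Conditions: 3 M aq. HCl/MeOH (1:5), 40 °C, stopped at full conversion
Reagents that add atoms: none
Why: Acid-catalysed acetal exchange with methanol frees the five phenols as dimethoxymethane, and dilute acid at moderate temperature is chosen so that the prenyl alkene, the ring alkene and the flavanone C2 centre should survive.

**Compound list**
1 | 2,4-dihydroxybenzaldehyde | O=Cc1ccc(O)cc1O | starting material
2 | 2,4-bis(methoxymethoxy)benzaldehyde | COCOc1ccc(C=O)c(OCOC)c1 | intermediate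
3 | (E)-3-[2,4-bis(methoxymethoxy)phenyl]prop-2-enal | COCOc1ccc(/C=C/C=O)c(OCOC)c1 | intermediate
4 | 2,4-dihydroxyacetophenone | CC(=O)c1ccc(O)cc1O | starting material
5 | 1-(2,4-dihydroxy-3-iodophenyl)ethanone | CC(=O)c1ccc(O)c(I)c1O | intermediate
6 | 1-[2-hydroxy-3-iodo-4-(methoxymethoxy)phenyl]ethanone | CC(=O)c1ccc(OCOC)c(I)c1O | intermediate
7 | aldol adduct, 3-[2,4-bis(methoxymethoxy)phenyl]-3-hydroxy-1-[2-hydroxy-3-iodo-4-(methoxymethoxy)phenyl]propan-1-one | COCOc1ccc(C(O)CC(=O)c2ccc(OCOC)c(I)c2O)c(OCOC)c1 | intermediate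
8 | (E)-3-[2,4-bis(methoxymethoxy)phenyl]-1-[2-hydroxy-3-iodo-4-(methoxymethoxy)phenyl]prop-2-en-1-one | COCOc1ccc(/C=C/C(=O)c2ccc(OCOC)c(I)c2O)c(OCOC)c1 | intermediate
9 | racemic 2-[2,4-bis(methoxymethoxy)phenyl]-8-iodo-7-(methoxymethoxy)chroman-4-one | COCOc1ccc2c(c1I)OC(c1ccc(OCOC)cc1OCOC)CC2=O | intermediate
10 | (2S)-2-[2,4-bis(methoxymethoxy)phenyl]-8-iodo-7-(methoxymethoxy)chroman-4-one | COCOc1ccc2c(c1I)O[C@H](c1ccc(OCOC)cc1OCOC)CC2=O | intermediate
11 | 2-methylbut-1-en-3-yne | C=C(C)C#C | starting material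
12 | tributyl[(1E)-3-methylbuta-1,3-dien-1-yl]stannane | C=C(C)/C=C/[Sn](CCCC)(CCCC)CCCC | intermediate
13 | (2S)-2-[2,4-bis(methoxymethoxy)phenyl]-7-(methoxymethoxy)-8-[(1E)-3-methylbuta-1,3-dien-1-yl]chroman-4-one | C=C(C)/C=C/c1c(OCOC)ccc2c1O[C@H](c1ccc(OCOC)cc1OCOC)CC2=O | intermediate
14 | (3S,4R,5S)-5-[2,4-bis(methoxymethoxy)phenyl]-3-{(2S)-2-[2,4-bis(methoxymethoxy)phenyl]-7-(methoxymethoxy)-4-oxochroman-8-yl}-1-methylcyclohex-1-ene-4-carbaldehyde | O=C[C@H]1[C@@H](c2c(OCOC)ccc3c2O[C@H](c2ccc(OCOC)cc2OCOC)CC3=O)C=C(C)C[C@@H]1c1ccc(OCOC)cc1OCOC | intermediate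
15 | propargylic alcohol from 14, 1-[(3S,4R,5S)-cyclohexen-4-yl]prop-2-yn-1-ol, carbinol epimers | C#CC(O)[C@H]1[C@@H](c2c(OCOC)ccc3c2O[C@H](c2ccc(OCOC)cc2OCOC)CC3=O)C=C(C)C[C@@H]1c1ccc(OCOC)cc1OCOC | intermediate
16 | C4 ethynyl ketone, 1-[(3S,4R,5S)-cyclohexen-4-yl]prop-2-yn-1-one with (2S)-flavanone and five MOM ethers | C#CC(=O)[C@H]1[C@@H](c2c(OCOC)ccc3c2O[C@H](c2ccc(OCOC)cc2OCOC)CC3=O)C=C(C)C[C@@H]1c1ccc(OCOC)cc1OCOC | intermediate
17 | methyl acetoacetate | CC(=O)CC(=O)OC | starting material
18 | prenyl bromide (1-bromo-3-methylbut-2-ene) | CC(C)=CCBr | starting material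
19 | methyl 2-acetyl-5-methylhex-4-enoate (racemic) | COC(=O)C(CC=C(C)C)C(C)=O | intermediate
20 | methyl 2-(3-methylbut-2-en-1-yl)-3-(trimethylsilyloxy)but-2-enoate | COC(=O)C(CC=C(C)C)=C(C)O[Si](C)(C)C | intermediate
21 | lithium dienolate of 20 | [Li]OC(OC)=C(CC=C(C)C)C(=C)O[Si](C)(C)C | intermediate
22 | 1-methoxy-2-(3-methylbut-2-enyl)-1,3-bis(trimethylsilyloxy)buta-1,3-diene | CO/C(O[Si](C)(C)C)=C(/CC=C(C)C)C(=C)O[Si](C)(C)C | intermediate
23 | cycloadduct, 6-methoxy-5-prenyl-4,6-bis(trimethylsilyloxy)cyclohexa-1,4-dien-1-yl ketone of the cyclohexene core (ketal carbon as a mixture) | COC1(O[Si](C)(C)C)C(CC=C(C)C)=C(O[Si](C)(C)C)CC=C1C(=O)[C@H]1[C@@H](c2c(OCOC)ccc3c2O[C@H](c2ccc(OCOC)cc2OCOC)CC3=O)C=C(C)C[C@@H]1c1ccc(OCOC)cc1OCOC | intermediate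
24 | bis(trimethylsilyl) ether of 25 | CC(C)=CCc1c(O[Si](C)(C)C)ccc(C(=O)[C@H]2[C@@H](c3c(OCOC)ccc4c3O[C@H](c3ccc(OCOC)cc3OCOC)CC4=O)C=C(C)C[C@@H]2c2ccc(OCOC)cc2OCOC)c1O[Si](C)(C)C | intermediate
25 | target with its five other phenols as MOM ethers (3S,4R,5S; flavanone 2S) | CC(C)=CCc1c(O)ccc(C(=O)[C@H]2[C@@H](c3c(OCOC)ccc4c3O[C@H](c3ccc(OCOC)cc3OCOC)CC4=O)C=C(C)C[C@@H]2c2ccc(OCOC)cc2OCOC)c1O | intermediate
26 | CNP0157992.1 (3S,4R,5S; flavanone 2S) | CC(C)=CCc1c(O)ccc(C(=O)[C@H]2[C@@H](c3c(O)ccc4c3O[C@H](c3ccc(O)cc3O)CC4=O)C=C(C)C[C@@H]2c2ccc(O)cc2O)c1O | target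

**Step count**
Total step count: 17.
Longest linear sequence: 11 steps (steps 3, 4, 5, 6, 7, 9, 10, 11, 12, 16, 17, from 4).

**Steps most likely to fail**

Step 10. The donor-substituted iminium ion may be too weak a dienophile for a diene whose reacting terminus carries an aryl group with two ortho oxygens, so the cycloaddition may be slow, the diene may oligomerise, and endo or facial selectivity may erode. The fallback sets out from 2 and 13 and comes back at 16, replacing the enal by a chelating dienophile and a chiral Lewis acid.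
- Aldehyde 2 is condensed with 3-hydroxy-3-methylbutan-2-one (LiOH, MeOH/H2O) to (E)-1-[2,4-bis(methoxymethoxy)phenyl]-4-hydroxy-4-methylpent-1-en-3-one F1, whose ketol binds a metal as a five-membered chelate.
- Cu(OTf)2 with 2,2'-isopropylidenebis(4-tert-butyl-2-oxazoline), in the antipode that leaves the Si face of C-β open, should catalyse the endo Diels–Alder reaction with 13 to the ketol adduct F2.
- NaIO4 in MeOH/H2O cleaves the ketol to the C4 carboxylic acid F3 with loss of acetone.
- 1-Chloro-N,N,2-trimethylprop-1-enylamine converts F3 under neutral conditions into the C4 acid chloride F4.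
- Acyl Stille coupling of F4 with tributyl(ethynyl)stannane (PdCl2(PPh3)2 cat., toluene) gives 16.

Step 16. The diene may add to the ynone in conjugate fashion without ring closure, may hydrolyse or decompose faster than it reacts with the hindered ynone, or the adduct may fail to lose methanol cleanly. The fallback sets out from 14 and comes back at 26, attaching the finished arene as an organolithium.
- Commercial 1,3-bis(methoxymethoxy)benzene is lithiated between its two acetal oxygens (n-BuLi, THF, 0 °C) and alkylated with 18 (CuI cat.) to 1,3-bis(methoxymethoxy)-2-(3-methylbut-2-enyl)benzene F5.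
- NBS in DMF at 0 °C should brominate para to one acetal oxygen, giving 1-bromo-2,4-bis(methoxymethoxy)-3-(3-methylbut-2-enyl)benzene F6.
- Bromine–lithium exchange (n-BuLi, THF, −78 °C) gives [2,4-bis(methoxymethoxy)-3-(3-methylbut-2-enyl)phenyl]lithium F7.
- F7 adds to aldehyde 14 to give the aryl carbinol F8.
- Dess–Martin oxidation gives the aryl ketone with seven MOM ethers F9, and HCl in MeOH removes all seven to give 26.

Step 17. Under acid, a phenol next to the prenyl group may add to the alkene (chroman formation), nearby phenols may ketalise the C4 ketone, or the flavanone ring may open and re-close with loss of configuration at C2. The fallback sets out from 25 and comes back at 26, masking the two phenols that flank the prenyl group during acetal cleavage.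
- t-BuMe2SiOTf and 2,6-lutidine in CH2Cl2 give the bis(tert-butyldimethylsilyl) ether of 25 F10.
- HCl in MeOH at rt removes the MOM ethers while the slower-cleaving aryl silyl ethers stay on, giving the bis(tert-butyldimethylsilyl) ether of 26 F11.
- Buffered fluoride (Bu4NF/AcOH, THF, 0 °C) frees the last two phenols to give 26.

**Further compounds**
F1 | step 10 | (E)-1-[2,4-bis(methoxymethoxy)phenyl]-4-hydroxy-4-methylpent-1-en-3-one | COCOc1ccc(/C=C/C(=O)C(C)(C)O)c(OCOC)c1
F2 | step 10 | ketol adduct, 1-[(3S,4R,5S)-cyclohexen-4-yl]-2-hydroxy-2-methylpropan-1-one | CC(C)(O)C(=O)[C@H]1[C@@H](c2c(OCOC)ccc3c2O[C@H](c2ccc(OCOC)cc2OCOC)CC3=O)C=C(C)C[C@@H]1c1ccc(OCOC)cc1OCOC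
F3 | step 10 | C4 carboxylic acid of the cyclohexene core | OC(=O)[C@H]1[C@@H](c2c(OCOC)ccc3c2O[C@H](c2ccc(OCOC)cc2OCOC)CC3=O)C=C(C)C[C@@H]1c1ccc(OCOC)cc1OCOC
F4 | step 10 | C4 acid chloride of the cyclohexene core | ClC(=O)[C@H]1[C@@H](c2c(OCOC)ccc3c2O[C@H](c2ccc(OCOC)cc2OCOC)CC3=O)C=C(C)C[C@@H]1c1ccc(OCOC)cc1OCOC
F5 | step 16 | 1,3-bis(methoxymethoxy)-2-(3-methylbut-2-enyl)benzene | COCOc1cccc(OCOC)c1CC=C(C)C
F6 | step 16 | 1-bromo-2,4-bis(methoxymethoxy)-3-(3-methylbut-2-enyl)benzene | COCOc1ccc(Br)c(OCOC)c1CC=C(C)C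
F7 | step 16 | [2,4-bis(methoxymethoxy)-3-(3-methylbut-2-enyl)phenyl]lithium | [Li]c1ccc(OCOC)c(CC=C(C)C)c1OCOC
F8 | step 16 | aryl carbinol from 14 and F7, carbinol epimers | COCOc1ccc(C(O)[C@H]2[C@@H](c3c(OCOC)ccc4c3O[C@H](c3ccc(OCOC)cc3OCOC)CC4=O)C=C(C)C[C@@H]2c2ccc(OCOC)cc2OCOC)c(OCOC)c1CC=C(C)C
F9 | step 16 | aryl ketone with seven MOM ethers | COCOc1ccc(C(=O)[C@H]2[C@@H](c3c(OCOC)ccc4c3O[C@H](c3ccc(OCOC)cc3OCOC)CC4=O)C=C(C)C[C@@H]2c2ccc(OCOC)cc2OCOC)c(OCOC)c1CC=C(C)C
F10 | step 17 | bis(tert-butyldimethylsilyl) ether of 25 | CC(C)=CCc1c(O[Si](C)(C)C(C)(C)C)ccc(C(=O)[C@H]2[C@@H](c3c(OCOC)ccc4c3O[C@H](c3ccc(OCOC)cc3OCOC)CC4=O)C=C(C)C[C@@H]2c2ccc(OCOC)cc2OCOC)c1O[Si](C)(C)C(C)(C)C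
F11 | step 17 | bis(tert-butyldimethylsilyl) ether of 26 | CC(C)=CCc1c(O[Si](C)(C)C(C)(C)C)ccc(C(=O)[C@H]2[C@@H](c3c(O)ccc4c3O[C@H](c3ccc(O)cc3O)CC4=O)C=C(C)C[C@@H]2c2ccc(O)cc2O)c1O[Si](C)(C)C(C)(C)C
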